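Compound numbers used throughout: starting materials and reagents that deliver atoms are 1, 2, 4, 8, 10, 15, 17 and 21; the key-step precursor is 12, its product 13, and the target is 23.

## Analysis of the target

The target 23 is a single cyclohexene ring with five oxygen functions on a seven-carbon skeleton. In the numbering used here, C1 is the quaternary carbinol carbon, C2 and C3 carry free hydroxyls, C4 carries the secondary benzoate, C5=C6 is the alkene and C7 is the exocyclic CH2 with the primary benzoate. The four contiguous stereocentres are 1S,2S,3S,4R: the C1 and C2 hydroxyls are cis, the C2 and C3 hydroxyls trans, the C3 hydroxyl and the C4 benzoate cis, and C7 lies on the face of O3 and O4, opposite O1 and O2. The sensitive groups are the allylic C4 benzoate, which sits cis to a free hydroxyl and would migrate to O3 under base, the tertiary allylic alcohol at C1, and the alkene, which rules out hydrogenolysis at any stage. The difficulty lies in the fully substituted oxygenated C1 next to three further stereocentres, in acylating exactly two of five oxygens, and in placing the alkene between C5 and C6. The plan rests on the chain C7–C1–C2–C3–C4, which has an oxygen on every carbon and is the C1–C5 chain of a D-hexopyranose; C2 and C3 of the target have the configuration of C3 and C4 of a D-glucoside. C1 with its oxygen and C7 then correspond to C2 and C1 of a 2-alkoxy glycal whose ring oxygen can become a C7 carbonyl oxygen, while C5 and C6 come from a vinyl group on sugar C5.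

## Retrosynthetic reasoning

23 from 22. The three O–H bonds at C1, C2 and C3 are freed last, from the tris(4-methoxybenzyl) ether 22. The benzoates are therefore installed while every other oxygen is an ether, and the ethers are removed oxidatively under neutral conditions. This avoids base (acyl shift from O4 to O3), strong acid and hydrogen.

22 from 20 and 21. Both ester C–O bonds are cut together. In diol 20 the only free hydroxyls are the two to be acylated, so one acylation with 21 serves both and no selectivity is needed.

20 from 18 via 19. The C5=C6 alkene next to the C4 carbinol is the retron of a selenoxide syn-elimination, which leads back to hydroxy selenide 18 with selenium on C5. The forward step must eliminate toward C6 and not toward the carbinol carbon, which is the normal course for β-hydroxy selenoxides.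

18 from 16 and 17. The C5–Se bond is cut to epoxide 16 and the selenolate made from 17. The face of the epoxide decides the regiochemistry. With the epoxide on the face of the C3 ether, diaxial opening at C5 runs through the chair that keeps the C2 and C3 ethers equatorial, and C5 is also remote from the electron-withdrawing C3 oxygen. Both effects agree, and the C4 oxygen comes out cis to O3 as the target requires. The epoxide on the other face was not chosen: its diaxial opening through the same chair would put the nucleophile on C4, against the electronic preference, and the C4 oxygen would later need inversion.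

16 from 14 and 15. The two epoxide C–O bonds are cut to alcohol 14. Its free C7 hydroxyl lies on the face where the epoxide is wanted, so it serves as the directing group for hydroperoxide 15 under vanadium catalysis. This is why C7 is not acylated earlier.

14 from 13. A C–H bond at C7 is removed, leading to aldehyde 13; the forward step is a simple hydride reduction.

13 from 12. Aldehyde 13 is a γ,δ-unsaturated aldehyde (C7=O, C1, C6, C5=C4), the retron of a Claisen rearrangement. Cutting C1–C6 and joining the carbonyl oxygen to C4 gives glycal 12. This cut removes the quaternary stereocentre and the carbocycle in one operation and leads to a pyranoid ring that already holds the C2 and C3 stereocentres. Cuts elsewhere in the ring lead to open chains in which C1 would need an external chiral reagent. The forward reaction must transfer the configuration of sugar C5 to the new quaternary carbon.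

12 from 11, and 11 from 9 and 10. The enol ether double bond of 12 comes from syn-elimination of sulfoxide 11, made from sulfide 9 and peracid 10. The β-thioglycoside is required because only there are the C1–S bond and H2 cis. The acid-labile enol ether is formed directly before the key step.

9 from 7 and 8, and 7 from 6. The C6=C7 bond is cut to aldehyde 7 and the ylide from 8, which adds the only carbon not present in the sugar. Aldehyde 7 comes from primary alcohol 6.

6 from 5, 5 from 3 and 4, and 3 from 1 and 2. The primary hydroxyl of 1 is masked with 2, the three secondary hydroxyls are etherified with 4, and the primary position is released again. The 4-methoxybenzyl group is chosen because it survives base, heat, hydride, peracid and selenolate and leaves at the end without hydrogen, base or strong acid.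

## Alternatives that were turned down

Alternative 1: Nozaki–Hiyama–Kishi closure of the C4–C5 bond.
- Disconnection: between the allylic carbinol carbon C4 and the alkene carbon C5, giving the open-chain (Z)-iodoalkene aldehyde A1 (C1/C2 as acetonide, O3 as silyl ether).
- Forward key step: CrCl2 with catalytic NiCl2 converts the alkenyl iodide (oxidative addition to zerovalent nickel, transmetallation to trivalent chromium) into an alkenylchromium species that adds to the aldehyde and closes the cyclohexene as A2.
- For: the ring closes with the C5=C6 alkene and the C4 oxygen already in place, so no oxidative transposition is needed. The reagent tolerates the benzoate. The expected trans relation of the new hydroxyl to the C3 ether costs nothing, because a Mitsunobu esterification would invert C4 and install the benzoate at once.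
- Against: A1 holds the quaternary C1 in an open chain, so that centre needs a separate reagent-controlled step. It must then be carried through a long linear sequence together with an epimerisable α-silyloxy aldehyde and a (Z)-iodoalkene built on a fully substituted carbon. Selectivity at C4 rests only on 1,2-induction from C3, and divalent chromium is needed in large excess.
- Comparison: A2 is nearer to 23 than aldehyde 13 is (about four steps against six), and on that point this plan is stronger. The chosen route offers instead a quaternary centre set by intramolecular chirality transfer from a stereocentre bought with the sugar, and a precursor 12 reached by seven routine operations.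

Alternative 2: Diels–Alder reaction of a 3-hydroxy-2-pyrone.
- Disconnection: the C1–C2 and C3–C4 bonds, leading to 3-hydroxy-2H-pyran-2-one A3 as diene and the β-silyl enone A4 as dienophile.
- Forward key step: a quinidine-derived bifunctional amine deprotonates A3 and steers its addition across A4 with the acetyl group endo, giving the bridged lactone A5. Its lactone carbonyl is C7, the lactone oxygen sits on C4, the bridgehead hydroxyl is the C1 hydroxyl, and acetyl and silyl mark C2 and C3.
- For: one catalytic step makes the ring, all four stereocentres (matching 23 after retentive Baeyer–Villiger and Fleming–Tamao oxidations), the C5=C6 alkene, the C4 oxygen and C7 at a useful oxidation level. It is independent of the chiral pool and shorter on paper.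
- Against: A4 is a β-substituted, hindered enone, a poor partner for this base-catalysed cycloaddition, and endo, regio- and enantioselectivity would all have to hold. A5 must then survive a peracid next to a strained alkene, an electrophilic aryl–silicon cleavage with peroxide oxidation next to an allylic lactone, and the risk of decarboxylative cycloreversion on warming. After lactone reduction, O7 and O4 must be benzoylated while O1, O2 and O3 are masked, which adds protecting-group steps.
- Comparison: this plan is more convergent and, if every step held, shorter and catalyst-controlled. The chosen route offers instead a secure absolute configuration and functional-group changes that are each routine on a robust cyclohexene.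

Alternative 3: desymmetrising epoxidation of a meso dienol.
- Disconnection: the C2–O and C3–O bonds of an epoxide, leading to the meso cyclohexa-2,5-dienol A6 with the tertiary C1 hydroxyl trans to the C4 benzoate.
- Forward key step: a chiral vanadium catalyst (VO(OiPr)3 with a C2-symmetric bishydroxamic acid) and hydroperoxide 15 binds the tertiary hydroxyl and delivers oxygen to one of the two enantiotopic alkenes on the hydroxyl face, giving epoxy ene A7.
- For: by far the shortest plan. A6 is a few steps from a simple phenol, both benzoates are present from the start, and the directed delivery puts the C2 oxygen cis to the C1 hydroxyl as required.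
- Against: A6 is a doubly allylic tertiary alcohol and a doubly allylic ester that can ionise and aromatise under Lewis-acidic conditions. A cyclic tertiary dienol is a demanding extension for this catalyst class, and the trans relation in A6 must be set first. Above all, A7 must be opened hydrolytically at C3 with inversion next to the C4 benzoate. There, neighbouring-group participation leads to retention or acyl migration, and attack at C2 gives the wrong diastereomer.
- Comparison: on step economy this plan is clearly stronger. The chosen route offers instead a C2/C3 trans-diol taken unchanged from the sugar, never made by an epoxide opening, and esters that never meet hydrolytic conditions.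

Key step: step 8

Remark on the chemistry: carbocycles carry the locants of the target (C1 quaternary, C2–C4 the following oxygen-bearing carbons, C5 and C6 the other ring carbons, C7 exocyclic) and pyranoid compounds carry sugar locants.

Remark on the chemistry: sulfoxide 11 is used as the mixture of epimers at sulfur, since both have H2 cis to the C1–S bond.

## Route

Step 1
Reactants: 1 phenyl 1-thio-β-D-glucopyranoside; 2 trityl chloride
Product: 3 phenyl 6-O-trityl-1-thio-β-D-glucopyranoside
Conditions: TrCl, pyridine, DMAP (cat.), 50 °C
Reagents that add atoms: trityl chloride 2, ClC(c1ccccc1)(c1ccccc1)c1ccccc1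
Why: Tritylation through the trityl cation is selective for the unhindered primary 6-OH, leaving the three secondary hydroxyls free for the next step.

Step 2
Reactants: 3 phenyl 6-O-trityl-1-thio-β-D-glucopyranoside; 4 4-methoxybenzyl chloride
Product: 5 phenyl 2,3,4-tri-O-(4-methoxybenzyl)-6-O-trityl-1-thio-β-D-glucopyranoside
Conditions: NaH, PMBCl, Bu4NI (cat.), DMF, 0 °C → rt
Reagents that add atoms: 4-methoxybenzyl chloride 4, COc1ccc(CCl)cc1
Why: Williamson etherification of the three secondary alkoxides (iodide catalysis); the trityl ether and the thioglycoside are inert to NaH.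

Step 3
Reactants: 5 phenyl 2,3,4-tri-O-(4-methoxybenzyl)-6-O-trityl-1-thio-β-D-glucopyranoside
Product: 6 phenyl 2,3,4-tri-O-(4-methoxybenzyl)-1-thio-β-D-glucopyranoside
Conditions: TsOH·H2O (cat.), MeOH–CH2Cl2, rt
Reagents that add atoms: none
Why: Acid-catalysed methanolysis of the trityl ether through the trityl cation, which ionises far more readily than a 4-methoxybenzyl ether or the thioacetal, frees only O6.

Step 4
Reactants: 6 phenyl 2,3,4-tri-O-(4-methoxybenzyl)-1-thio-β-D-glucopyranoside
Product: 7 phenyl 2,3,4-tri-O-(4-methoxybenzyl)-1-thio-β-D-gluco-hexodialdo-1,5-pyranoside (C6 aldehyde)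
Conditions: Dess–Martin periodinane, pyridine, CH2Cl2, 0 °C → rt; used crude
Reagents that add atoms: none
Why: Dess–Martin oxidation of the primary alcohol under buffered, non-basic conditions spares the sulfide and avoids epimerisation at C5 or β-elimination of the C4 ether.

Step 5
Reactants: 7 phenyl 2,3,4-tri-O-(4-methoxybenzyl)-1-thio-β-D-gluco-hexodialdo-1,5-pyranoside; 8 methyltriphenylphosphonium bromide
Product: 9 phenyl 6,7-dideoxy-2,3,4-tri-O-(4-methoxybenzyl)-1-thio-β-D-gluco-hept-6-enopyranoside
Conditions: Ph3PCH3Br, KN(SiMe3)2, THF, −78 → 0 °C
Reagents that add atoms: methyltriphenylphosphonium bromide 8, C[P+](c1ccccc1)(c1ccccc1)c1ccccc1.[Br-]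
Why: Wittig methylenation with the non-stabilised ylide turns C6 into the vinyl group; addition to the aldehyde at low temperature outruns enolisation, so C5 keeps its configuration.

Step 6
Reactants: 9 phenyl 6,7-dideoxy-2,3,4-tri-O-(4-methoxybenzyl)-1-thio-β-D-gluco-hept-6-enopyranoside; 10 3-chloroperoxybenzoic acid
Product: 11 phenyl 6,7-dideoxy-2,3,4-tri-O-(4-methoxybenzyl)-1-thio-β-D-gluco-hept-6-enopyranoside S-oxide (both epimers at sulfur)
Conditions: mCPBA (1 equiv), CH2Cl2, −78 °C
Reagents that add atoms: 3-chloroperoxybenzoic acid 10, OOC(=O)c1cccc(Cl)c1
Why: Electrophilic oxidation of the sulfide by one equivalent of peracid at low temperature is much faster than epoxidation of the monosubstituted alkene or over-oxidation to the sulfone.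

Step 7
Reactants: 11 phenyl 6,7-dideoxy-2,3,4-tri-O-(4-methoxybenzyl)-1-thio-β-D-gluco-hept-6-enopyranoside S-oxide
Product: 12 (2R,3R,4S)-2-ethenyl-3,4,5-tris[(4-methoxybenzyl)oxy]-3,4-dihydro-2H-pyran (the 2,3,4-tri-O-PMB 5-vinyl 2-alkoxy-D-glucal)
Conditions: iPr2NEt, toluene, 110 °C
Reagents that add atoms: none
Why: Thermal sulfoxide syn-elimination (Ei): in the β-thioglycoside the C1–S bond and H2 are cis, so the five-membered transition state is reachable and the C1=C2 enol ether forms; the amine keeps the acid-labile glycal from protonation.

Step 8
Reactants: 12 (2R,3R,4S)-2-ethenyl-3,4,5-tris[(4-methoxybenzyl)oxy]-3,4-dihydro-2H-pyran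
Product: 13 (1R,2S,3R)-1,2,3-tris[(4-methoxybenzyl)oxy]cyclohex-4-ene-1-carbaldehyde
Conditions: 1,2-dichlorobenzene (degassed), 2,6-di-tert-butyl-4-methylpyridine (cat.), sealed tube, 220–240 °C
Reagents that add atoms: none
Why: Thermal Claisen rearrangement: the enol ether (sugar C1=C2–O5) and the vinyl group on sugar C5 form an allyl vinyl ether, and heating drives a concerted suprafacial [3,3] shift in which the C2–C7 bond forms, the C5–O5 bond breaks and the ring oxygen becomes the aldehyde oxygen. The closest known reaction type is the thermal carbocyclisation of 5-vinyl glycals to cyclohexene carbaldehydes; this substrate differs only by the ether on the bond-forming enol carbon, which makes the enol ether more electron-rich and does not block the terminus. The six-membered carbocycle closes by this sigmatropic C–C bond formation between two termini held on one dihydropyran, so the transition state is necessarily a boat (a bicyclo[2.2.2]octadiene-like array) and the pyran ring is exchanged for the cyclohexene. The new quaternary stereocentre (C1 of the carbocycle, sugar C2) is controlled by the configuration of sugar C5: the vinyl group can bond only to the enol-ether face on which it is held, the face of O3 and opposite O4, so the formyl group emerges trans to the neighbouring C2 ether and cis to the C3 ether. The step needs periselectivity over homolytic or [1,3] shifts of the 4-methoxybenzyl enol ether and over acid-catalysed hydrolysis or allylic ionisation of the glycal; the pre-organised intramolecular geometry favours the [3,3] path, and the hindered base with exclusion of acid and oxygen guards against the others. The aldehyde formed has no α-hydrogen, so it can neither epimerise nor lose the β-ether, and the new C=O bond makes the step irreversible.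

Step 9
Reactants: 13 (1R,2S,3R)-1,2,3-tris[(4-methoxybenzyl)oxy]cyclohex-4-ene-1-carbaldehyde
Product: 14 [(1S,2S,3R)-1,2,3-tris[(4-methoxybenzyl)oxy]cyclohex-4-en-1-yl]methanol
Conditions: NaBH4, MeOH–THF, 0 °C
Reagents that add atoms: none
Why: Hydride reduction of the non-enolisable aldehyde gives the primary alcohol without touching a stereocentre.

Step 10
Reactants: 14 [(1S,2S,3R)-1,2,3-tris[(4-methoxybenzyl)oxy]cyclohex-4-en-1-yl]methanol; 15 tert-butyl hydroperoxide
Product: 16 [(1S,2S,3R,4R,5R)-4,5-epoxy-1,2,3-tris[(4-methoxybenzyl)oxy]cyclohexyl]methanol (epoxide oxygen cis to the CH2OH group and to the C3 ether)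
Conditions: VO(acac)2 (cat.), tBuOOH, toluene, rt → 40 °C
Reagents that add atoms: tert-butyl hydroperoxide 15, CC(C)(C)OO
Why: Hydroxyl-directed vanadium-catalysed epoxidation of a bishomoallylic alcohol: the vanadium alkyl peroxide bound at the C7 oxygen reaches the alkene only from the face carrying the CH2OH group, which is also the face of the C3 ether, and so sets C4 and C5; unbound alkenes and the ethers are inert to this reagent.

Step 11
Reactants: 16 [(1S,2S,3R,4R,5R)-4,5-epoxy-1,2,3-tris[(4-methoxybenzyl)oxy]cyclohexyl]methanol; 17 diphenyl diselenide
Product: 18 [(1S,2S,3R,4S,5S)-4-hydroxy-1,2,3-tris[(4-methoxybenzyl)oxy]-5-(phenylselanyl)cyclohexyl]methanol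
Conditions: (PhSe)2, NaBH4, EtOH, reflux
Reagents that add atoms: diphenyl diselenide 17, c1ccccc1[Se][Se]c1ccccc1
Why: SN2 epoxide opening by benzeneselenolate: trans-diaxial (Fürst–Plattner) attack at C5 runs through the chair with the C2 and C3 ethers equatorial, and C5 is also the carbon remote from the electron-withdrawing C3 oxygen, so both effects point to C5; the C4 oxygen keeps the configuration set in step 10.

Step 12
Reactants: 18 [(1S,2S,3R,4S,5S)-4-hydroxy-1,2,3-tris[(4-methoxybenzyl)oxy]-5-(phenylselanyl)cyclohexyl]methanol
Product: 20 [(1S,2S,3R,4R)-4-hydroxy-1,2,3-tris[(4-methoxybenzyl)oxy]cyclohex-5-en-1-yl]methanol, via selenoxide 19 (not isolated)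
Conditions: H2O2 (30%, excess), pyridine, THF, 0 °C → rt
Reagents that add atoms: none
Why: Oxidation to the selenoxide and spontaneous selenoxide syn-elimination, which for β-hydroxy selenoxides goes away from the carbinol carbon, here toward C6, gives the C5=C6 allylic alcohol with C4 unchanged.

Step 13
Reactants: 20 [(1S,2S,3R,4R)-4-hydroxy-1,2,3-tris[(4-methoxybenzyl)oxy]cyclohex-5-en-1-yl]methanol; 21 benzoyl chloride
Product: 22 [(1S,2S,3R,4R)-4-(benzoyloxy)-1,2,3-tris[(4-methoxybenzyl)oxy]cyclohex-5-en-1-yl]methyl benzoate
Conditions: BzCl, pyridine, DMAP (cat.), CH2Cl2, 0 °C → rt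
Reagents that add atoms: benzoyl chloride 21, O=C(Cl)c1ccccc1
Why: DMAP-catalysed acylation of the primary C7 hydroxyl and the secondary allylic C4 hydroxyl; all other oxygens are ethers, so no selectivity is required and no acyl migration is possible.

Step 14
Reactants: 22 [(1S,2S,3R,4R)-4-(benzoyloxy)-1,2,3-tris[(4-methoxybenzyl)oxy]cyclohex-5-en-1-yl]methyl benzoate
Product: 23 [(1S,2S,3S,4R)-4-(benzoyloxy)-1,2,3-trihydroxycyclohex-5-en-1-yl]methyl benzoate (target)
Conditions: DDQ, CH2Cl2–pH 7 phosphate buffer, 0 °C → rt
Reagents that add atoms: none
Why: Oxidative cleavage of the three 4-methoxybenzyl ethers by DDQ (hydride abstraction to the oxocarbenium ion, then hydrolysis) under buffered neutral conditions leaves the alkene and both benzoates in place and avoids the base that would move the C4 benzoate to O3.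

## Compound list

1 | phenyl 1-thio-β-D-glucopyranoside | OC[C@H]1O[C@@H](Sc2ccccc2)[C@H](O)[C@@H](O)[C@@H]1O | starting material
2 | trityl chloride | ClC(c1ccccc1)(c1ccccc1)c1ccccc1 | starting material
3 | phenyl 6-O-trityl-1-thio-β-D-glucopyranoside | C(c1ccccc1)(c1ccccc1)(c1ccccc1)OC[C@H]1O[C@@H](Sc2ccccc2)[C@H](O)[C@@H](O)[C@@H]1O | intermediate
4 | 4-methoxybenzyl chloride | COc1ccc(CCl)cc1 | starting material
5 | phenyl 2,3,4-tri-O-(4-methoxybenzyl)-6-O-trityl-1-thio-β-D-glucopyranoside | C(c1ccccc1)(c1ccccc1)(c1ccccc1)OC[C@H]1O[C@@H](Sc2ccccc2)[C@H](OCc2ccc(OC)cc2)[C@@H](OCc2ccc(OC)cc2)[C@@H]1OCc1ccc(OC)cc1 | intermediate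
6 | phenyl 2,3,4-tri-O-(4-methoxybenzyl)-1-thio-β-D-glucopyranoside | OC[C@H]1O[C@@H](Sc2ccccc2)[C@H](OCc2ccc(OC)cc2)[C@@H](OCc2ccc(OC)cc2)[C@@H]1OCc1ccc(OC)cc1 | intermediate
7 | phenyl 2,3,4-tri-O-(4-methoxybenzyl)-1-thio-β-D-gluco-hexodialdo-1,5-pyranoside | O=C[C@H]1O[C@@H](Sc2ccccc2)[C@H](OCc2ccc(OC)cc2)[C@@H](OCc2ccc(OC)cc2)[C@@H]1OCc1ccc(OC)cc1 | intermediate
8 | methyltriphenylphosphonium bromide | C[P+](c1ccccc1)(c1ccccc1)c1ccccc1.[Br-] | starting material
9 | phenyl 6,7-dideoxy-2,3,4-tri-O-(4-methoxybenzyl)-1-thio-β-D-gluco-hept-6-enopyranoside | C=C[C@H]1O[C@@H](Sc2ccccc2)[C@H](OCc2ccc(OC)cc2)[C@@H](OCc2ccc(OC)cc2)[C@@H]1OCc1ccc(OC)cc1 | intermediate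
10 | 3-chloroperoxybenzoic acid | OOC(=O)c1cccc(Cl)c1 | starting material
11 | phenyl 6,7-dideoxy-2,3,4-tri-O-(4-methoxybenzyl)-1-thio-β-D-gluco-hept-6-enopyranoside S-oxide (both sulfur epimers) | C=C[C@H]1O[C@@H](S(=O)c2ccccc2)[C@H](OCc2ccc(OC)cc2)[C@@H](OCc2ccc(OC)cc2)[C@@H]1OCc1ccc(OC)cc1 | intermediate
12 | (2R,3R,4S)-2-ethenyl-3,4,5-tris[(4-methoxybenzyl)oxy]-3,4-dihydro-2H-pyran | C=C[C@H]1OC=C(OCc2ccc(OC)cc2)[C@@H](OCc2ccc(OC)cc2)[C@@H]1OCc1ccc(OC)cc1 | intermediate
13 | (1R,2S,3R)-1,2,3-tris[(4-methoxybenzyl)oxy]cyclohex-4-ene-1-carbaldehyde | O=C[C@@]1(OCc2ccc(OC)cc2)CC=C[C@@H](OCc2ccc(OC)cc2)[C@@H]1OCc1ccc(OC)cc1 | intermediate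
14 | [(1S,2S,3R)-1,2,3-tris[(4-methoxybenzyl)oxy]cyclohex-4-en-1-yl]methanol | OC[C@@]1(OCc2ccc(OC)cc2)CC=C[C@@H](OCc2ccc(OC)cc2)[C@@H]1OCc1ccc(OC)cc1 | intermediate
15 | tert-butyl hydroperoxide | CC(C)(C)OO | starting material
16 | [(1S,2S,3R,4R,5R)-4,5-epoxy-1,2,3-tris[(4-methoxybenzyl)oxy]cyclohexyl]methanol | OC[C@@]1(OCc2ccc(OC)cc2)C[C@H]3O[C@H]3[C@@H](OCc2ccc(OC)cc2)[C@@H]1OCc1ccc(OC)cc1 | intermediate
17 | diphenyl diselenide | c1ccccc1[Se][Se]c1ccccc1 | starting material
18 | [(1S,2S,3R,4S,5S)-4-hydroxy-1,2,3-tris[(4-methoxybenzyl)oxy]-5-(phenylselanyl)cyclohexyl]methanol | OC[C@@]1(OCc2ccc(OC)cc2)C[C@H]([Se]c2ccccc2)[C@@H](O)[C@@H](OCc2ccc(OC)cc2)[C@@H]1OCc1ccc(OC)cc1 | intermediate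
19 | selenoxide of 18 (Se-oxide, both selenium epimers) | OC[C@@]1(OCc2ccc(OC)cc2)C[C@H]([Se](=O)c2ccccc2)[C@@H](O)[C@@H](OCc2ccc(OC)cc2)[C@@H]1OCc1ccc(OC)cc1 | intermediate (not isolated)
20 | [(1S,2S,3R,4R)-4-hydroxy-1,2,3-tris[(4-methoxybenzyl)oxy]cyclohex-5-en-1-yl]methanol | OC[C@@]1(OCc2ccc(OC)cc2)C=C[C@@H](O)[C@@H](OCc2ccc(OC)cc2)[C@@H]1OCc1ccc(OC)cc1 | intermediate
21 | benzoyl chloride | O=C(Cl)c1ccccc1 | starting material
22 | [(1S,2S,3R,4R)-4-(benzoyloxy)-1,2,3-tris[(4-methoxybenzyl)oxy]cyclohex-5-en-1-yl]methyl benzoate | O=C(OC[C@@]1(OCc2ccc(OC)cc2)C=C[C@@H](OC(=O)c2ccccc2)[C@@H](OCc2ccc(OC)cc2)[C@@H]1OCc1ccc(OC)cc1)c1ccccc1 | intermediate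
23 | [(1S,2S,3S,4R)-4-(benzoyloxy)-1,2,3-trihydroxycyclohex-5-en-1-yl]methyl benzoate | O=C(OC[C@@]1(O)C=C[C@@H](OC(=O)c2ccccc2)[C@@H](O)[C@@H]1O)c1ccccc1 | target

## Step count and risk

Total step count: 14. Longest linear sequence: 14 steps, from 1 to 23.

The least certain steps are the following.

Step 8 (key step). The boat transition state demands a temperature above 200 °C. At that temperature the 4-methoxybenzyl enol ether may fragment by benzylic C–O homolysis or a [1,3] shift, or the glycal may be lost through traces of acid, before the [3,3] shift is complete. The fallback leaves the thermal pericyclic path. Setting out from 12, iBu3Al in toluene at 0 °C → rt complexes the ring oxygen, ionises the C5–O bond to an allyl cation and aluminium enolate pair that recombines at the same two carbons, and reduces the resulting aldehyde by β-hydride transfer. The route is rejoined at alcohol 14, with step 9 omitted.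

Step 7. The anomeric sulfoxide may ionise at C1–S (anomerisation or hydrolysis) faster than it eliminates, or the sulfenic acid may add back to the electron-rich enol ether. The fallback is an ionic elimination. Setting out from 11, Tf2O with 2,6-di-tert-butyl-4-methylpyridine in CH2Cl2 at −78 → 0 °C activates the sulfoxide to 6,7-dideoxy-2,3,4-tri-O-(4-methoxybenzyl)-α-D-gluco-hept-6-enopyranosyl trifluoromethanesulfonate F1. In the absence of an acceptor, F1 loses H2 to the hindered base and returns to the route at 12.

Step 10. Oxygen transfer may be slow, or facial selectivity poor. The directing hydroxyl is bishomoallylic and must take an axial position next to the C3 ether to reach the alkene. The fallback avoids the epoxide. Setting out from 14, photo-oxygenation (O2, tetraphenylporphyrin, visible light, CH2Cl2; Schenck ene reaction) should bond oxygen to C4 and take a hydrogen from C6 on the same face, because the C3 hydrogen geminal to an ether is not abstracted. This would give [(1S,2S,3S,4R)-4-hydroperoxy-1,2,3-tris[(4-methoxybenzyl)oxy]cyclohex-5-en-1-yl]methanol F2. Reduction with PPh3 rejoins the route at 20, with steps 11 and 12 omitted. The facial outcome of this ene reaction depends on which half-chair reacts and the reaction is slow on 1,2-disubstituted cyclohexenes, so it is a reserve only.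

Step 11. Substitution at C5 may be slow because the axial C1 ether lies syn to the incoming selenolate, and competing attack at C4 would then become visible. The fallback replaces substitution by elimination. Setting out from 16, LiNEt2 in Et2O–hexane at reflux promotes the epoxide to allylic alcohol rearrangement. The only hydrogen syn to the epoxide oxygen on a neighbouring carbon is on C6, so the C5=C6 alkene and the C4 alkoxide form directly. The route is rejoined at 20, with step 12 omitted.

Step 14. Once the first hydroxyl is free, the oxidised 4-methoxybenzyl group of a neighbouring ether may be captured intramolecularly as a cyclic 4-methoxybenzylidene acetal (most easily across the cis O1/O2 pair). Acyl migration from O4 to O3 may also occur during prolonged handling. The fallback is non-oxidative. Setting out from 22, TfOH (cat.) with 1,3-dimethoxybenzene in CH2Cl2 at rt transfers the three 4-methoxybenzyl cations to the arene. The route is rejoined at 23.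

## Further compounds

F0 | step 8 | none | none
F1 | step 7 | 6,7-dideoxy-2,3,4-tri-O-(4-methoxybenzyl)-α-D-gluco-hept-6-enopyranosyl trifluoromethanesulfonate | C=C[C@H]1O[C@H](OS(=O)(=O)C(F)(F)F)[C@H](OCc2ccc(OC)cc2)[C@@H](OCc2ccc(OC)cc2)[C@@H]1OCc1ccc(OC)cc1
F2 | step 10 | [(1S,2S,3S,4R)-4-hydroperoxy-1,2,3-tris[(4-methoxybenzyl)oxy]cyclohex-5-en-1-yl]methanol | OC[C@@]1(OCc2ccc(OC)cc2)C=C[C@@H](OO)[C@@H](OCc2ccc(OC)cc2)[C@@H]1OCc1ccc(OC)cc1
F0 | step 11 | none | none
F0 | step 14 | none | none
A1 | alternative 1 | open-chain (Z)-iodoalkene aldehyde: [5-[1-(tert-butyldimethylsilyloxy)-2-oxoethyl]-4-[(Z)-2-iodoethenyl]-2,2-dimethyl-1,3-dioxolan-4-yl]methyl benzoate, configuration as in A2 | O=C(c1ccccc1)OC[C@]1(/C=C\I)OC(C)(C)O[C@H]1[C@H](O[Si](C)(C)C(C)(C)C)C=O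
A2 | alternative 1 | cyclohexenol with C1/C2 acetonide, C3 silyl ether and C4 hydroxyl trans to the C3 ether | O=C(c1ccccc1)OC[C@@]12C=C[C@H](O)[C@@H](O[Si](C)(C)C(C)(C)C)[C@@H]1OC(C)(C)O2
A3 | alternative 2 | 3-hydroxy-2H-pyran-2-one | O=C1OC=CC=C1O
A4 | alternative 2 | (E)-4-[dimethyl(phenyl)silyl]but-3-en-2-one | CC(=O)/C=C/[Si](C)(C)c1ccccc1
A5 | alternative 2 | bridged lactone (2-oxabicyclo[2.2.2]octenone) with bridgehead hydroxyl, endo acetyl at C2 and silyl at C3 | O=C2[C@@]1(O)C=C[C@@H](O2)[C@@H]([Si](C)(C)c3ccccc3)[C@@H]1C(C)=O
A6 | alternative 3 | meso 4-(benzoyloxy)-1-(benzoyloxymethyl)cyclohexa-2,5-dien-1-ol, hydroxyl trans to the C4 benzoate | O=C(c1ccccc1)OC[C@@]1(O)C=C[C@@H](OC(=O)c2ccccc2)C=C1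
A7 | alternative 3 | C2–C3 epoxy ene dibenzoate, epoxide cis to the C1 hydroxyl | O=C(c1ccccc1)OC[C@@]1(O)C=C[C@@H](OC(=O)c3ccccc3)[C@@H]2O[C@H]12
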